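## Retrosynthetic overview

1. Target 18 ⇐ double C-prenylation of the only unsubstituted ring carbon of hydroxy-trione 15, as in the lupulone-type prenylation of acylphloroglucinols.
2. 15 ⇐ intramolecular Claisen closure of open-chain triketone 14; this forms the six-membered carbocycle (second and final ring), with the acyl acetal as acyl donor.
3. 14 ⇐ oxidation of 13 ⇐ key intermolecular aldol: terminal carbanion of the dianion of 5-methylhexane-2,4-dione 11 plus the non-enolisable α-oxy aldehyde 10.
4. 10 ⇐ cis-dioxolanone 7 (temporary five-membered ring, formed first) by enolate hydroxymethylation and oxidation; the quaternary carbinol centre is set here by self-regeneration of stereocentres.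
5. 7 ⇐ (R)-2-hydroxy-5-methylhex-4-enoic acid 4 ⇐ methyl (R)-glycidate 1 + isobutenyl Grignard 2.

Assumption: the target is one enol tautomer of a β-triketone; its single stereocentre (the ring carbinol carbon) is R in the tautomer drawn, and all tautomers are treated as the same compound.

## Route

Step 1
Reactants: 1 methyl (2R)-oxirane-2-carboxylate; 2 (2-methylprop-1-en-1-yl)magnesium bromide
Product: 3 methyl (2R)-2-hydroxy-5-methylhex-4-enoate
Conditions: 2 (1.3 equiv), copper monoiodide CuI (10 mol%), THF, −40 to −20 °C; sat. aq. NH4Cl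
Reagents that add atoms: none
Why: Copper-catalysed Grignard opening of the epoxide (organocuprate SN2 attack at the unsubstituted terminal carbon) is faster than ester addition at low temperature and leaves the C2 stereocentre untouched, so the R configuration of 1 is carried into 3.

Step 2
Reactants: 3 methyl (2R)-2-hydroxy-5-methylhex-4-enoate
Product: 4 (2R)-2-hydroxy-5-methylhex-4-enoic acid
Conditions: LiOH·H2O (1.5 equiv), THF/H2O 3:1, 0 °C; cold 1 M HCl to pH 3
Reagents that add atoms: lithium hydroxide, [Li+].[OH-]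
Why: Mild ester saponification at 0 °C does not epimerise an α-hydroxy ester, and the trisubstituted alkene survives the brief cold acidification.

Step 3
Reactants: 4 (2R)-2-hydroxy-5-methylhex-4-enoic acid
Product: 5 trimethylsilyl (2R)-5-methyl-2-[(trimethylsilyl)oxy]hex-4-enoate
Conditions: Me3SiCl (2.3 equiv), Et3N (2.5 equiv), CH2Cl2, 0 °C to rt; filter, concentrate
Reagents that add atoms: chlorotrimethylsilane, C[Si](C)(C)Cl
Why: Exhaustive O-silylation (silyl ether and silyl ester formation) prepares the hydroxy acid for an aprotic acetalisation, so no strong Brønsted acid meets the prenyl double bond.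

Step 4
Reactants: 5 trimethylsilyl (2R)-5-methyl-2-[(trimethylsilyl)oxy]hex-4-enoate; 6 2,2-dimethylpropanal (pivalaldehyde)
Product: 7 (2R,5R)-2-tert-butyl-5-(3-methylbut-2-en-1-yl)-1,3-dioxolan-4-one
Conditions: 6 (1.5 equiv), Me3SiOTf (5 mol%), CH2Cl2, −25 °C, 16 h; pyridine quench; chromatography
Reagents that add atoms: none
Why: Silyl triflate-catalysed acetalisation (Seebach dioxolanone formation, low-temperature silyl variant) closes the acyl acetal with tert-butyl cis to the side chain (typically ≥ 20:1, minor trans isomer removed), so the new 2R acetal centre is set by the existing 5R centre and later relays the chirality.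

Step 5
Reactants: 7 (2R,5R)-2-tert-butyl-5-(3-methylbut-2-en-1-yl)-1,3-dioxolan-4-one
Product: 9 (2R,5S)-2-tert-butyl-5-(hydroxymethyl)-5-(3-methylbut-2-en-1-yl)-1,3-dioxolan-4-one, via lithium dioxolanone enolate 8 (not isolated)
Conditions: LiN(iPr)2 (1.1 equiv), THF, −78 °C, 30 min; CH2O gas (excess, from cracked paraformaldehyde), −78 °C; sat. aq. NH4Cl at −78 °C
Reagents that add atoms: formaldehyde, C=O
Why: Aldol addition of the Seebach enolate to formaldehyde (self-regeneration of stereocentres): the planar enolate is attacked on the face opposite the tert-butyl group, so CH2OH replaces the former hydrogen with retention and the quaternary carbinol centre forms with dr typically > 95:5.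

Step 6
Reactants: 9 (2R,5S)-2-tert-butyl-5-(hydroxymethyl)-5-(3-methylbut-2-en-1-yl)-1,3-dioxolan-4-one
Product: 10 (2R,4S)-2-tert-butyl-4-(3-methylbut-2-en-1-yl)-5-oxo-1,3-dioxolane-4-carbaldehyde
Conditions: Dess–Martin periodinane (1.3 equiv), pyridine (3 equiv), CH2Cl2, 0 °C to rt
Reagents that add atoms: none
Why: Dess–Martin oxidation converts the neopentyl primary alcohol into the aldehyde under buffered conditions, and the product has no α-hydrogen, so the quaternary centre cannot epimerise.

Step 7
Reactants: 10 (2R,4S)-2-tert-butyl-4-(3-methylbut-2-en-1-yl)-5-oxo-1,3-dioxolane-4-carbaldehyde; 11 5-methylhexane-2,4-dione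
Product: 13 (2R,5S)-2-tert-butyl-5-(1-hydroxy-6-methyl-3,5-dioxoheptyl)-5-(3-methylbut-2-en-1-yl)-1,3-dioxolan-4-one, via dilithium diketone dianion 12 (not isolated)
Conditions: 11 (1.5 equiv), LiN(iPr)2 (3.1 equiv), THF, 0 °C, 45 min; cool to −78 °C, add 10, 1 h; sat. aq. NH4Cl at −78 °C
Reagents that add atoms: none
Why: Intermolecular aldol addition of a Hauser-type β-diketone dianion: its terminal carbanion (methyl side, not isopropyl side) adds to the non-enolisable aldehyde far faster than to the lactone carbonyl at −78 °C, joining the two fragments; the new carbinol centre forms as a mixture that is erased in step 8.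

Step 8
Reactants: 13 (2R,5S)-2-tert-butyl-5-(1-hydroxy-6-methyl-3,5-dioxoheptyl)-5-(3-methylbut-2-en-1-yl)-1,3-dioxolan-4-one
Product: 14 (2R,5S)-2-tert-butyl-5-(6-methyl-3,5-dioxoheptanoyl)-5-(3-methylbut-2-en-1-yl)-1,3-dioxolan-4-one
Conditions: Dess–Martin periodinane (1.5 equiv), pyridine (3 equiv), CH2Cl2, 0 °C
Reagents that add atoms: none
Why: Dess–Martin oxidation of the δ-hydroxy-β-diketone gives the 1,3,5-triketone (the usual follow-up to a dianion aldol) without touching the alkene or the acyl acetal.

Step 9
Reactants: 14 (2R,5S)-2-tert-butyl-5-(6-methyl-3,5-dioxoheptanoyl)-5-(3-methylbut-2-en-1-yl)-1,3-dioxolan-4-one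
Product: 15 (6R)-5,6-dihydroxy-6-(3-methylbut-2-en-1-yl)-4-(2-methylpropanoyl)cyclohex-4-ene-1,3-dione
Conditions: LiN(SiMe3)2 (2.5 equiv), THF, −78 to 0 °C; cold 1 M HCl to pH 2–3; argon
Reagents that add atoms: none
Why: Intramolecular Claisen (Dieckmann-type) condensation: the doubly activated carbon next to the isobutyryl group attacks the activated acyl-acetal carbonyl to close the six-membered carbocycle, the expelled hemiacetal sheds pivalaldehyde to reveal the tertiary alcohol, the stabilised 2-acyl-1,3-dione anion makes the step irreversible, and the quaternary stereocentre is not involved.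

Step 10
Reactants: 15 (6R)-5,6-dihydroxy-6-(3-methylbut-2-en-1-yl)-4-(2-methylpropanoyl)cyclohex-4-ene-1,3-dione; 16 1-bromo-3-methylbut-2-ene (prenyl bromide)
Product: 18 (6R)-5,6-dihydroxy-2,2,6-tris(3-methylbut-2-en-1-yl)-4-(2-methylpropanoyl)cyclohex-4-ene-1,3-dione, via monoprenylated trione 17 (not isolated)
Conditions: NaOMe (3.2 equiv), MeOH, −10 °C; 16 (2.3 equiv) added slowly, −10 to 0 °C; cold 1 M HCl to pH 3; argon
Reagents that add atoms: none
Why: Twofold C-alkylation of the cyclic 1,3-dione enolate with an allylic bromide in a protic medium (the prenylation that turns acylphloroglucinols into lupulones) occurs at the only unsubstituted ring carbon, the acyl-bearing carbon being blocked; the new quaternary carbon carries two identical groups, so no stereocentre is created and the carbinol centre is untouched.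

## Compound list

1 | methyl (2R)-oxirane-2-carboxylate (methyl (R)-glycidate) | COC(=O)[C@H]1CO1 | starting material
2 | (2-methylprop-1-en-1-yl)magnesium bromide | CC(C)=C[Mg]Br | starting material
3 | methyl (2R)-2-hydroxy-5-methylhex-4-enoate | COC(=O)[C@H](O)CC=C(C)C | intermediate
4 | (2R)-2-hydroxy-5-methylhex-4-enoic acid | OC(=O)[C@H](O)CC=C(C)C | intermediate
5 | trimethylsilyl (2R)-5-methyl-2-[(trimethylsilyl)oxy]hex-4-enoate | C[Si](C)(C)OC(=O)[C@H](O[Si](C)(C)C)CC=C(C)C | intermediate
6 | 2,2-dimethylpropanal (pivalaldehyde) | CC(C)(C)C=O | starting material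
7 | (2R,5R)-2-tert-butyl-5-(3-methylbut-2-en-1-yl)-1,3-dioxolan-4-one (cis) | CC(C)(C)[C@H]1OC(=O)[C@@H](CC=C(C)C)O1 | intermediate
8 | lithium (2R)-2-tert-butyl-5-(3-methylbut-2-en-1-yl)-1,3-dioxol-4-olate (enolate of 7, formed in the flask) | [Li+].CC(C)(C)[C@H]1OC([O-])=C(CC=C(C)C)O1 | intermediate
9 | (2R,5S)-2-tert-butyl-5-(hydroxymethyl)-5-(3-methylbut-2-en-1-yl)-1,3-dioxolan-4-one | CC(C)(C)[C@H]1OC(=O)[C@@](CO)(CC=C(C)C)O1 | intermediate
10 | (2R,4S)-2-tert-butyl-4-(3-methylbut-2-en-1-yl)-5-oxo-1,3-dioxolane-4-carbaldehyde | CC(C)(C)[C@H]1OC(=O)[C@@](C=O)(CC=C(C)C)O1 | intermediate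
11 | 5-methylhexane-2,4-dione | CC(C)C(=O)CC(C)=O | starting material
12 | dilithium 5-methylhexa-1,3-diene-2,4-bis(olate) (dianion of 11, formed in the flask) | [Li+].[Li+].C=C([O-])C=C([O-])C(C)C | intermediate
13 | (2R,5S)-2-tert-butyl-5-(1-hydroxy-6-methyl-3,5-dioxoheptyl)-5-(3-methylbut-2-en-1-yl)-1,3-dioxolan-4-one (both carbinol epimers) | CC(C)(C)[C@H]1OC(=O)[C@@](C(O)CC(=O)CC(=O)C(C)C)(CC=C(C)C)O1 | intermediate
14 | (2R,5S)-2-tert-butyl-5-(6-methyl-3,5-dioxoheptanoyl)-5-(3-methylbut-2-en-1-yl)-1,3-dioxolan-4-one | CC(C)(C)[C@H]1OC(=O)[C@@](C(=O)CC(=O)CC(=O)C(C)C)(CC=C(C)C)O1 | intermediate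
15 | (6R)-5,6-dihydroxy-6-(3-methylbut-2-en-1-yl)-4-(2-methylpropanoyl)cyclohex-4-ene-1,3-dione (one tautomer) | CC(C)C(=O)C1=C(O)[C@](O)(CC=C(C)C)C(=O)CC1=O | intermediate
16 | 1-bromo-3-methylbut-2-ene (prenyl bromide) | CC(C)=CCBr | starting material
17 | (6R)-5,6-dihydroxy-2,6-bis(3-methylbut-2-en-1-yl)-4-(2-methylpropanoyl)cyclohex-4-ene-1,3-dione (one tautomer, C2 enolisable, formed in the flask) | CC(C)=CCC1C(=O)C(C(=O)C(C)C)=C(O)[C@](O)(CC=C(C)C)C1=O | intermediate
18 | (6R)-5,6-dihydroxy-2,2,6-tris(3-methylbut-2-en-1-yl)-4-(2-methylpropanoyl)cyclohex-4-ene-1,3-dione (CNP0442339.2) | CC(C)=CCC1(CC=C(C)C)C(=O)C(C(=O)C(C)C)=C(O)[C@](O)(CC=C(C)C)C1=O | target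

## Totals and risk

Total step count: 10. Longest linear sequence: 10 steps (1 to 18).

Steps most likely to fail:

Step 10 (double C-prenylation). O-prenylation and incomplete second alkylation can lower the yield, and the α-ketol is base-sensitive. The fallback sets out from 15 and comes back at 18. Treat 15 with allyl methyl carbonate (2.2 equiv) and the zerovalent palladium catalyst Pd(PPh3)4 (5 mol%) in THF at rt (Tsuji–Trost allylation; O-allyl products re-ionise and funnel to carbon). This gives (6R)-5,6-dihydroxy-6-(3-methylbut-2-en-1-yl)-4-(2-methylpropanoyl)-2,2-di(prop-2-en-1-yl)cyclohex-4-ene-1,3-dione F3. Olefin cross-metathesis of F3 with excess 2-methylbut-2-ene and second-generation Grubbs catalyst (5 mol%) in CH2Cl2 at 40 °C converts both allyl groups into prenyl groups and delivers 18; the existing prenyl group is degenerate under these conditions.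

Step 9 (ring-closing Claisen on the acyl acetal). O-acylation to an enol lactone or decomposition of the lithium polyanion may compete. The fallback sets out from 14 and comes back at 15. Methanolysis of the acyl acetal with NaOMe (2.3 equiv) in MeOH at −20 to 0 °C, the triketone being protected as its enolate, gives the open-chain ester methyl (2S)-2-hydroxy-8-methyl-2-(3-methylbut-2-en-1-yl)-3,5,7-trioxononanoate F2. F2 is then cyclised thermodynamically with Mg(OMe)2 (3 equiv) in MeOH at 40 °C, a magnesium-templated Claisen condensation of a 3,5,7-triketo ester of the kind used in biomimetic acylphloroglucinol formation, to give 15.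

Step 5 (hydroxymethylation with gaseous formaldehyde). Formaldehyde polymerisation, enolate decomposition or retro-aldol on warming can erode the yield. The fallback sets out from 7 and comes back at 9. Enolate 8, generated from 7 as before, is alkylated at −78 °C in THF with 4-methoxybenzyl chloromethyl ether (SN2 alkylation, again anti to the tert-butyl group). This gives (2R,5S)-2-tert-butyl-5-{[(4-methoxyphenyl)methoxy]methyl}-5-(3-methylbut-2-en-1-yl)-1,3-dioxolan-4-one F1. Oxidative ether cleavage of F1 with DDQ in CH2Cl2/pH 7 buffer at 0 °C gives 9.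

## Further compounds

F1 | step 5 | (2R,5S)-2-tert-butyl-5-{[(4-methoxyphenyl)methoxy]methyl}-5-(3-methylbut-2-en-1-yl)-1,3-dioxolan-4-one | CC(C)(C)[C@H]1OC(=O)[C@@](COCc2ccc(OC)cc2)(CC=C(C)C)O1
F2 | step 9 | methyl (2S)-2-hydroxy-8-methyl-2-(3-methylbut-2-en-1-yl)-3,5,7-trioxononanoate | COC(=O)[C@@](C(=O)CC(=O)CC(=O)C(C)C)(CC=C(C)C)O
F3 | step 10 | (6R)-5,6-dihydroxy-6-(3-methylbut-2-en-1-yl)-4-(2-methylpropanoyl)-2,2-di(prop-2-en-1-yl)cyclohex-4-ene-1,3-dione | C=CCC1(CC=C)C(=O)C(C(=O)C(C)C)=C(O)[C@](O)(CC=C(C)C)C1=O
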